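**Retrosynthetic overview**

Ring A is the 3,5-dihydroxyphenoxy end, ring B the central ring and ring C the 2,4,6-trihydroxyphenyl end; the strategy rests on ring A being a 5-aryloxyresorcinol, with its three oxygens on alternate carbons (carbons 1, 3 and 5 of ring A, carbon 1 bearing the ether oxygen to ring B).
Key disconnection: ring A comes from carbon monoxide 11 and the 3-acetoxy-1,4-enyne 10 by [Rh(CO)2Cl]2-catalysed carbonylative (5+1) benzannulation. CO becomes carbon 5 of ring A with its hydroxyl, the migrating acetate delivers the oxygen on carbon 3, and the enol ether carbon of 10 becomes carbon 1 with the ether oxygen to ring B already attached (new ring-A bonds: carbon 4 to carbon 5, carbon 5 to carbon 6, carbon 3 to oxygen).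
10 comes from 2-aryloxyacrolein 7, ethynylmagnesium bromide 8 and Ac2O; 7 from aryloxyacetaldehyde 6 and formaldehyde; 6 from acetal 5.
5 comes from Ullmann C–O coupling of bromide 3 with 2,4,6-trimethoxyphenol 4, which forms the ether bond between rings B and C at carbon 4 of ring B; 3 comes from O-alkylation of 4-bromo-2,6-dimethoxyphenol 1 with bromoacetal 2 at the hindered hydroxyl on carbon 1 of ring B.
Ring order: rings B and C are bought and joined first (step 2); ring A is the only ring built (step 6); methanolysis and BBr3 then free the seven hydroxyls.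

Key step: step 6

Remark on the chemistry: the target has no stereocentre; the single stereocentre of 9 and 10 is carried as the racemate and is destroyed in step 6.

**Route**

Step 1
Reactants: 1 4-bromo-2,6-dimethoxyphenol; 2 bromoacetaldehyde diethyl acetal
Product: 3 5-bromo-2-(2,2-diethoxyethoxy)-1,3-dimethoxybenzene
Conditions: K2CO3, DMF, 120 °C
Reagents that add atoms: none
Why: Williamson ether synthesis, in which the phenoxide of 1, although flanked by two methoxy groups, should displace the primary bromide on heating while the aryl bromide stays untouched.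

Step 2
Reactants: 3 5-bromo-2-(2,2-diethoxyethoxy)-1,3-dimethoxybenzene; 4 2,4,6-trimethoxyphenol
Product: 5 2-(2,2-diethoxyethoxy)-1,3-dimethoxy-5-(2,4,6-trimethoxyphenoxy)benzene
Conditions: CuI (10 mol%), picolinic acid (20 mol%), K3PO4, DMSO, 100 °C, argon
Reagents that add atoms: none
Why: Ullmann-type diaryl ether coupling with a CuI/picolinic acid system suited to 2,6-disubstituted phenols and electron-rich aryl bromides; the bromide of 3 has two free ortho positions and the acetal is inert to K3PO4.

Step 3
Reactants: 5 2-(2,2-diethoxyethoxy)-1,3-dimethoxy-5-(2,4,6-trimethoxyphenoxy)benzene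
Product: 6 2-[2,6-dimethoxy-4-(2,4,6-trimethoxyphenoxy)phenoxy]acetaldehyde
Conditions: 1 M aq. HCl, THF, 40 °C
Reagents that add atoms: water, O
Why: Acid-catalysed acetal hydrolysis; benzofuran-type cyclisation is excluded because both ortho positions of ring B carry methoxy groups, and dilute aqueous acid keeps the aldehyde hydrated and unreactive toward ring C.

Step 4
Reactants: 6 2-[2,6-dimethoxy-4-(2,4,6-trimethoxyphenoxy)phenoxy]acetaldehyde
Product: 7 2-[2,6-dimethoxy-4-(2,4,6-trimethoxyphenoxy)phenoxy]prop-2-enal
Conditions: 37% aq. HCHO, pyrrolidine (10 mol%), EtCO2H (10 mol%), i-PrOH, 45 °C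
Reagents that add atoms: formaldehyde, C=O
Why: Organocatalytic Mannich-type α-methylenation (enamine addition to the formaldehyde iminium ion, then β-elimination of the amine), a reaction known for aldehydes with an α-oxygen substituent; only catalytic iminium is present, so ring C should not be aminomethylated, and enal 7 is used at once.

Step 5
Reactants: 7 2-[2,6-dimethoxy-4-(2,4,6-trimethoxyphenoxy)phenoxy]prop-2-enal; 8 ethynylmagnesium bromide
Product: 10 4-[2,6-dimethoxy-4-(2,4,6-trimethoxyphenoxy)phenoxy]pent-4-en-1-yn-3-yl acetate (racemic), via bromomagnesium alkoxide 9 (not isolated)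
Conditions: HC≡CMgBr (1.2 equiv), THF, −78 → 0 °C; then Ac2O, DMAP (cat.), 0 °C → rt
Reagents that add atoms: acetic anhydride, CC(=O)OC(C)=O
Why: Grignard 1,2-addition of the alkynyl reagent to the enal carbonyl followed by O-acylation of the magnesium alkoxide in the same flask; the new stereocentre forms without control, which does not matter because step 6 destroys it.

Step 6
Reactants: 10 4-[2,6-dimethoxy-4-(2,4,6-trimethoxyphenoxy)phenoxy]pent-4-en-1-yn-3-yl acetate (racemic); 11 carbon monoxide
Product: 14 3-[2,6-dimethoxy-4-(2,4,6-trimethoxyphenoxy)phenoxy]-5-hydroxyphenyl acetate, via dienylketene 12 (not isolated), via cyclohexadienone 13 (not isolated)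
Conditions: [Rh(CO)2Cl]2 (5 mol%), CO (20 atm), CH2Cl2, 80 °C, autoclave
Reagents that add atoms: none
Why: The terminal alkyne of 10 is π-activated by monovalent rhodium, the acetate carbonyl oxygen adds to the internal alkyne carbon, and opening of the resulting five-membered dioxolenium ion shifts the acetoxy group from carbon 3 to carbon 2 of the enyne (Rautenstrauch-type 1,2-acyloxy migration), leaving a dienyl rhodium carbene at the former alkyne terminus. CO inserts into the carbene to give dienylketene 12 (or the equivalent acyl rhodacycle), which closes ring A by thermal disrotatory 6π-electrocyclisation between the ketene carbon (carbon 5 of ring A) and the enol ether CH2 (carbon 6 of ring A), and dienone 13 then aromatises by tautomerisation to phenol 14. The closest known reaction is the [Rh(CO)2Cl]2-catalysed carbonylative (5+1) benzannulation of 3-acyloxy-1,4-enynes to resorcinol monoesters, applied here to an enyne whose alkene carries an aryloxy group in place of a carbon substituent, which makes the closing terminus more nucleophilic toward the ketene. No stereocentre is created and the one in 10 is erased, so racemic 10 serves. The step needs 1,2- and not 1,3-acyloxy migration, which the unsubstituted alkyne terminus secures, and a cis relation of ketene and enol ether across the new double bond between carbons 2 and 3 of ring A, which the cyclic dioxolenium intermediate delivers. The 1,3,5-oxygen pattern follows from the chain itself, since the CO carbon, the acetoxy carbon and the enol ether carbon are each one CH apart.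

Step 7
Reactants: 14 3-[2,6-dimethoxy-4-(2,4,6-trimethoxyphenoxy)phenoxy]-5-hydroxyphenyl acetate
Product: 15 5-[2,6-dimethoxy-4-(2,4,6-trimethoxyphenoxy)phenoxy]benzene-1,3-diol
Conditions: K2CO3 (0.2 equiv), MeOH, 0 °C → rt, argon
Reagents that add atoms: none
Why: Base-catalysed transesterification (Zemplén-type methanolysis) of the aryl acetate, which should be far faster than any reaction of the aryl methyl or diaryl ethers.

Step 8
Reactants: 15 5-[2,6-dimethoxy-4-(2,4,6-trimethoxyphenoxy)phenoxy]benzene-1,3-diol
Product: 16 triphlorethol A, 5-[2,6-dihydroxy-4-(2,4,6-trihydroxyphenoxy)phenoxy]benzene-1,3-diol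
Conditions: BBr3 (12 equiv), CH2Cl2, −78 °C → rt, argon; then H2O, 0 °C
Reagents that add atoms: none
Why: Lewis acid cleavage of the five aryl methyl ethers by BBr3 (bromide attacks the O-methyl carbon of the boron-complexed ether); the two diaryl ether bonds should survive because bromide cannot attack an aryl carbon.

**Compound list**

1 | 4-bromo-2,6-dimethoxyphenol | COc1cc(Br)cc(OC)c1O | starting material
2 | bromoacetaldehyde diethyl acetal | CCOC(CBr)OCC | starting material
3 | 5-bromo-2-(2,2-diethoxyethoxy)-1,3-dimethoxybenzene | CCOC(COc1c(OC)cc(Br)cc1OC)OCC | intermediate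
4 | 2,4,6-trimethoxyphenol | COc1cc(OC)c(O)c(OC)c1 | starting material
5 | 2-(2,2-diethoxyethoxy)-1,3-dimethoxy-5-(2,4,6-trimethoxyphenoxy)benzene | CCOC(COc1c(OC)cc(Oc2c(OC)cc(OC)cc2OC)cc1OC)OCC | intermediate
6 | 2-[2,6-dimethoxy-4-(2,4,6-trimethoxyphenoxy)phenoxy]acetaldehyde | O=CCOc1c(OC)cc(Oc2c(OC)cc(OC)cc2OC)cc1OC | intermediate
7 | 2-[2,6-dimethoxy-4-(2,4,6-trimethoxyphenoxy)phenoxy]prop-2-enal | C=C(C=O)Oc1c(OC)cc(Oc2c(OC)cc(OC)cc2OC)cc1OC | intermediate
8 | ethynylmagnesium bromide | C#C[Mg]Br | starting material
9 | bromomagnesium 4-[2,6-dimethoxy-4-(2,4,6-trimethoxyphenoxy)phenoxy]pent-4-en-1-yn-3-olate (racemic; not isolated) | C#CC(O[Mg]Br)C(=C)Oc1c(OC)cc(Oc2c(OC)cc(OC)cc2OC)cc1OC | intermediate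
10 | 4-[2,6-dimethoxy-4-(2,4,6-trimethoxyphenoxy)phenoxy]pent-4-en-1-yn-3-yl acetate (racemic) | C#CC(OC(C)=O)C(=C)Oc1c(OC)cc(Oc2c(OC)cc(OC)cc2OC)cc1OC | intermediate
11 | carbon monoxide | [C-]#[O+] | starting material
12 | (3E)-3-acetoxy-5-[2,6-dimethoxy-4-(2,4,6-trimethoxyphenoxy)phenoxy]hexa-1,3,5-trien-1-one (dienylketene; ketene and enol ether carbons cis across the central double bond; not isolated) | O=C=C/C(OC(C)=O)=C\C(=C)Oc1c(OC)cc(Oc2c(OC)cc(OC)cc2OC)cc1OC | intermediate
13 | 3-acetoxy-5-[2,6-dimethoxy-4-(2,4,6-trimethoxyphenoxy)phenoxy]cyclohexa-2,4-dien-1-one (not isolated) | O=C1C=C(OC(C)=O)C=C(Oc2c(OC)cc(Oc3c(OC)cc(OC)cc3OC)cc2OC)C1 | intermediate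
14 | 3-[2,6-dimethoxy-4-(2,4,6-trimethoxyphenoxy)phenoxy]-5-hydroxyphenyl acetate | CC(=O)Oc1cc(O)cc(Oc2c(OC)cc(Oc3c(OC)cc(OC)cc3OC)cc2OC)c1 | intermediate
15 | 5-[2,6-dimethoxy-4-(2,4,6-trimethoxyphenoxy)phenoxy]benzene-1,3-diol | Oc1cc(O)cc(Oc2c(OC)cc(Oc3c(OC)cc(OC)cc3OC)cc2OC)c1 | intermediate
16 | triphlorethol A, 5-[2,6-dihydroxy-4-(2,4,6-trihydroxyphenoxy)phenoxy]benzene-1,3-diol | Oc1cc(O)cc(Oc2c(O)cc(Oc3c(O)cc(O)cc3O)cc2O)c1 | target

**Step count and risks**

Total step count: 8. Longest linear sequence: 8 steps (1 → 16); all other inputs are purchased.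

Steps most likely to fail:

Step 6. After the acetoxy shift the rhodium carbene may be captured by the electron-rich aryloxy alkene before CO inserts (Rautenstrauch-type five-membered ring closure). The acetate may also take the 1,3-shift to an allenyl acetate, or the enol ether may be cleaved by traces of acid, so that no resorcinol forms. The fallback buys ring A instead of building it and uses known chemistry. It sets out from 1, whose hindered hydroxyl (on carbon 1 of ring B) is arylated with 1-iodo-3,5-dimethoxybenzene (COc1cc(I)cc(OC)c1) under CuI, picolinic acid and K3PO4 in DMSO at 80 °C. The iodide should react well ahead of the deactivated bromide of the phenoxide, giving 5-bromo-2-(3,5-dimethoxyphenoxy)-1,3-dimethoxybenzene F1. A second Ullmann coupling of F1 with 4 under the conditions of step 2 should give 2-(3,5-dimethoxyphenoxy)-1,3-dimethoxy-5-(2,4,6-trimethoxyphenoxy)benzene F2, the heptamethyl ether. BBr3 in CH2Cl2 then cleaves all seven methyl ethers, and the route is rejoined at 16.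

Step 2. Copper insertion into the electron-rich bromide of 3 may be slow, while the hindered, easily oxidised phenoxide of 4 is consumed by oxidation and 3 is reduced to the arene, so that ether formation is outrun. The fallback makes the aryl halide electron-poor and brings in the oxygen on carbon 1 of ring B afterwards. It sets out from 4, which is coupled with 4-bromo-2,6-dimethoxybenzaldehyde (COc1cc(Br)cc(OC)c1C=O) under CuI, picolinic acid and K3PO4 in DMSO at 90 °C. The para-formyl group activates the bromide for both copper insertion and direct addition–elimination, and the product should be 2,6-dimethoxy-4-(2,4,6-trimethoxyphenoxy)benzaldehyde F3. Baeyer–Villiger (Dakin-type) oxidation with mCPBA in CH2Cl2, where the electron-rich aryl group migrates, gives 2,6-dimethoxy-4-(2,4,6-trimethoxyphenoxy)phenyl formate F4. Methanolysis with catalytic K2CO3 in MeOH gives 2,6-dimethoxy-4-(2,4,6-trimethoxyphenoxy)phenol F5. Alkylation of F5 with 2 (K2CO3, DMF, 120 °C, as in step 1) rejoins the route at 5.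

Step 8. Ether cleavage may stop at partly methylated phenols, and the electron-rich heptaphenol may oxidise in air during aqueous work-up and chromatography, leaving a mixture that cannot be purified as free phenols. The fallback isolates the product as a stable derivative. It sets out from 15, which is treated with BBr3 as in step 8; the crude phenol is acetylated without purification (Ac2O, pyridine, DMAP) to triphlorethol A heptaacetate F6. F6 can be chromatographed and crystallised free of partly methylated material. Acid-catalysed methanolysis (1.25 M HCl in MeOH, argon, rt) and evaporation then return the route at 16 without chromatography of the free phenol.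

**Further compounds**

F1 | step 6 | 5-bromo-2-(3,5-dimethoxyphenoxy)-1,3-dimethoxybenzene | COc1cc(OC)cc(Oc2c(OC)cc(Br)cc2OC)c1
F2 | step 6 | 2-(3,5-dimethoxyphenoxy)-1,3-dimethoxy-5-(2,4,6-trimethoxyphenoxy)benzene | COc1cc(OC)cc(Oc2c(OC)cc(Oc3c(OC)cc(OC)cc3OC)cc2OC)c1
F3 | step 2 | 2,6-dimethoxy-4-(2,4,6-trimethoxyphenoxy)benzaldehyde | COc1cc(OC)c(Oc2cc(OC)c(C=O)c(OC)c2)c(OC)c1
F4 | step 2 | 2,6-dimethoxy-4-(2,4,6-trimethoxyphenoxy)phenyl formate | COc1cc(OC)c(Oc2cc(OC)c(OC=O)c(OC)c2)c(OC)c1
F5 | step 2 | 2,6-dimethoxy-4-(2,4,6-trimethoxyphenoxy)phenol | COc1cc(OC)c(Oc2cc(OC)c(O)c(OC)c2)c(OC)c1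
F6 | step 8 | triphlorethol A heptaacetate, 5-[2,6-diacetoxy-4-(2,4,6-triacetoxyphenoxy)phenoxy]-1,3-phenylene diacetate | CC(=O)Oc1cc(OC(C)=O)cc(Oc2c(OC(C)=O)cc(Oc3c(OC(C)=O)cc(OC(C)=O)cc3OC(C)=O)cc2OC(C)=O)c1
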